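**Retrosynthetic overview**
1. The target is (3S)-7,2',4'-trihydroxy-8,3'-diprenylisoflavan. It comes from its tris(allyl ether) 30 by deallylation with a zerovalent palladium catalyst.
2. Ring C (the dihydropyran) is the only ring built. It is closed late by Mitsunobu O1–C2 etherification of phenol alcohol 28; rings A and B both come from resorcinol.
3. 28 comes from imide 25 (auxiliary reduced off, silyl ether cleaved). 25 comes from aldol adduct 23 by ionic deoxygenation of the benzylic C4 hydroxyl.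
4. The key C3–C4 bond is made by an Evans boron syn-aldol between fragment B imide 18 and fragment A aldehyde 20. This sets C3.
5. Both fragments come from 2,4-dihydroxy-3-prenylbenzaldehyde 8 (two directed ortho-lithiations of resorcinol bis-MOM ether). 18 follows by bis-allylation and TosMIC one-carbon homologation to the arylacetic acid.

Assumption: the stereocentre is taken exactly as written in the SMILES, which corresponds to (3S).

Abbreviations: prenyl = 3-methylbut-2-en-1-yl; allyl = prop-2-en-1-yl; MOM = methoxymethyl; TBS = tert-butyldimethylsilyl; Ts = 4-methylphenylsulfonyl; ArA = 4-(allyloxy)-2-(TBS-oxy)-3-prenylphenyl; ArB = 2,4-bis(allyloxy)-3-prenylphenyl.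

**Route**

Step 1
Reactants: 1 resorcinol
Product: 2 1,3-bis(methoxymethoxy)benzene
Conditions: MOMCl (2.5 equiv), iPr2NEt (3 equiv), CH2Cl2, 0 °C → rt
Reagents that add atoms: chloromethyl methyl ether (MOMCl), COCCl
Why: Williamson-type O-alkylation of both phenols gives the bis-MOM ether, whose two acetal oxygens direct the next two lithiations.

Step 2
Reactants: 2 1,3-bis(methoxymethoxy)benzene
Product: 4 1,3-bis(methoxymethoxy)-2-prenylbenzene, via aryllithium 3 (not isolated)
Conditions: n-BuLi (1.1 equiv), THF, 0 °C → rt; then prenyl bromide, −78 °C → rt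
Reagents that add atoms: prenyl bromide, CC(C)=CCBr
Why: Directed ortho-metalation occurs at the position flanked by both MOM ethers, and SN2 alkylation of the aryllithium with the primary allylic bromide installs the prenyl group.

Step 3
Reactants: 4 1,3-bis(methoxymethoxy)-2-prenylbenzene
Product: 7 2,4-bis(methoxymethoxy)-3-prenylbenzaldehyde, via aryllithium 5 (not isolated), via lithium hemiaminal alkoxide 6 (not isolated)
Conditions: n-BuLi (1.2 equiv), TMEDA (1.2 equiv), THF, −20 → 0 °C; then DMF, −78 °C → rt; H2O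
Reagents that add atoms: N,N-dimethylformamide, CN(C)C=O
Why: A second directed ortho-metalation next to a MOM ether followed by formylation with DMF (Bouveault-type) gives the aldehyde after hydrolysis of the stable tetrahedral adduct.

Step 4
Reactants: 7 2,4-bis(methoxymethoxy)-3-prenylbenzaldehyde
Product: 8 2,4-dihydroxy-3-prenylbenzaldehyde
Conditions: 3 M aq HCl, MeOH, rt → 40 °C
Reagents that add atoms: none
Why: Acid-catalysed acetal exchange removes both MOM groups, and the electron-poor formyl-substituted phenol is slow to cyclise onto the prenyl group under these mild conditions.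

Step 5
Reactants: 8 2,4-dihydroxy-3-prenylbenzaldehyde
Product: 9 2,4-bis(allyloxy)-3-prenylbenzaldehyde
Conditions: allyl bromide (3 equiv), K2CO3 (3 equiv), DMF, 60 °C
Reagents that add atoms: allyl bromide, C=CCBr
Why: Williamson etherification with excess reagent in DMF alkylates both phenols, including the hydrogen-bonded 2-OH, giving ethers that survive base, hydride and Lewis acid and are removed at the end without acid.

Step 6
Reactants: 9 2,4-bis(allyloxy)-3-prenylbenzaldehyde
Product: 12 2-[2,4-bis(allyloxy)-3-prenylphenyl]acetonitrile, via tosyloxazoline 10 (not isolated), via N-alkenylformamide 11 (not isolated)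
Conditions: TosMIC (1.3 equiv), t-BuOK (2.5 equiv), DME, −50 °C; then MeOH, reflux
Reagents that add atoms: tosylmethyl isocyanide (TosMIC), Cc1ccc(cc1)S(=O)(=O)C[N+]#[C-]
Why: In the Van Leusen reductive cyanation the TosMIC anion adds to the aldehyde, the adduct cyclises and ring-opens, and methanolysis expels methyl formate and sulfinate to leave the one-carbon-homologated nitrile.

Step 7
Reactants: 12 2-[2,4-bis(allyloxy)-3-prenylphenyl]acetonitrile
Product: 15 2-[2,4-bis(allyloxy)-3-prenylphenyl]acetic acid, via primary amide 13 (not isolated), via potassium carboxylate 14 (not isolated)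
Conditions: KOH, EtOH/H2O, reflux; then 1 M HCl to pH 2, 0 °C
Reagents that add atoms: water, O; potassium hydroxide, [K+].[OH-]
Why: Alkaline nitrile hydrolysis proceeds through the amide to the carboxylate, and allyl aryl ethers and the prenyl group are inert to aqueous hydroxide.

Step 8
Reactants: 15 2-[2,4-bis(allyloxy)-3-prenylphenyl]acetic acid; 16 (4R)-4-benzyl-1,3-oxazolidin-2-one
Product: 18 (4R)-4-benzyl-3-{2-[2,4-bis(allyloxy)-3-prenylphenyl]acetyl}-1,3-oxazolidin-2-one, via mixed pivalic anhydride 17 (not isolated)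
Conditions: PivCl, Et3N, THF, −20 °C; then LiCl, 16, rt
Reagents that add atoms: none
Why: N-acylation of the oxazolidinone by the mixed anhydride (LiCl-promoted) attaches the chiral auxiliary, with attack at the less hindered arylacetyl carbonyl.

Step 9
Reactants: 8 2,4-dihydroxy-3-prenylbenzaldehyde
Product: 19 4-(allyloxy)-2-hydroxy-3-prenylbenzaldehyde
Conditions: allyl bromide (1.05 equiv), K2CO3 (1.1 equiv), acetone, 40 °C
Reagents that add atoms: allyl bromide, C=CCBr
Why: Regioselective Williamson etherification occurs at the 4-OH because the 2-OH is held in a hydrogen bond to the formyl group and is much less nucleophilic.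

Step 10
Reactants: 19 4-(allyloxy)-2-hydroxy-3-prenylbenzaldehyde
Product: 20 4-(allyloxy)-2-(TBS-oxy)-3-prenylbenzaldehyde
Conditions: TBSOTf (1.3 equiv), 2,6-lutidine (2 equiv), CH2Cl2, 0 °C
Reagents that add atoms: tert-butyldimethylsilyl triflate, CC(C)(C)[Si](C)(C)OS(=O)(=O)C(F)(F)F
Why: Silylation with the reactive silyl triflate caps the hindered chelated phenol as an ether that is orthogonal to the allyl ethers and can later be removed with fluoride.

Step 11
Reactants: 18 (4R)-4-benzyl-3-{2-[2,4-bis(allyloxy)-3-prenylphenyl]acetyl}-1,3-oxazolidin-2-one; 20 4-(allyloxy)-2-(TBS-oxy)-3-prenylbenzaldehyde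
Product: 23 (4R)-4-benzyl-3-[(2R,3R)-2-ArB-3-ArA-3-hydroxypropanoyl]-1,3-oxazolidin-2-one, via boron enolate 21 (not isolated), via boron aldolate 22 (not isolated)
Conditions: n-Bu2BOTf (1.2 equiv), iPr2NEt (1.4 equiv), CH2Cl2, −78 → 0 °C; then 20, −78 → 0 °C; then pH 7 buffer, MeOH, 30% H2O2, 0 °C
Reagents that add atoms: none
Why: In this Evans syn-aldol the Z-boron enolate reacts through a closed Zimmerman–Traxler transition state on the face away from the benzyl group of the (R)-auxiliary, which forms the C3–C4 bond and sets the future C3 in the sense that becomes (3S).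

Step 12
Reactants: 23 (4R)-4-benzyl-3-[(2R,3R)-2-ArB-3-ArA-3-hydroxypropanoyl]-1,3-oxazolidin-2-one
Product: 25 (4R)-4-benzyl-3-[(2S)-2-ArB-3-ArA-propanoyl]-1,3-oxazolidin-2-one, via benzylic cation 24 (not isolated)
Conditions: Et3SiH (5 equiv), BF3·OEt2 (2 equiv), CH2Cl2, −78 → −30 °C
Reagents that add atoms: none
Why: Ionic hydrogenation works because the carbinol is ortho and para to oxygen, so it ionises at low temperature and the cation is trapped by silane hydride, while the neighbouring stereocentre is untouched and the low temperature spares the prenyl, allyl and silyl groups.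

Step 13
Reactants: 25 (4R)-4-benzyl-3-[(2S)-2-ArB-3-ArA-propanoyl]-1,3-oxazolidin-2-one
Product: 27 (2S)-2-ArB-3-ArA-propan-1-ol, via aldehyde 26 (not isolated)
Conditions: LiBH4 (2.5 equiv), H2O (1 equiv), THF, 0 °C
Reagents that add atoms: none
Why: Reductive cleavage at the exocyclic imide carbonyl releases the auxiliary, and the transient aldehyde is reduced faster than it enolises, so the benzylic stereocentre is retained and is no longer next to a carbonyl.

Step 14
Reactants: 27 (2S)-2-ArB-3-ArA-propan-1-ol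
Product: 28 (2S)-3-[4-(allyloxy)-2-hydroxy-3-prenylphenyl]-2-ArB-propan-1-ol
Conditions: TBAF (1.1 equiv), AcOH (1.1 equiv), THF, 0 °C
Reagents that add atoms: none
Why: Buffered fluoride desilylation frees only the ring A phenol that will become O1, leaving all allyl ethers in place.

Step 15
Reactants: 28 (2S)-3-[4-(allyloxy)-2-hydroxy-3-prenylphenyl]-2-ArB-propan-1-ol
Product: 30 (3S)-7-(allyloxy)-3-[2,4-bis(allyloxy)-3-prenylphenyl]-8-prenylchromane, via oxyphosphonium phenoxide 29 (not isolated)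
Conditions: PPh3 (1.5 equiv), DIAD (1.5 equiv), THF (0.01 M), 0 °C → rt
Reagents that add atoms: none
Why: Intramolecular Mitsunobu etherification (6-exo-tet displacement at the primary carbon by the only free phenol) closes ring C without touching the stereocentre, and the protected ring B oxygens cannot compete to form a five-membered ring.

Step 16
Reactants: 30 (3S)-7-(allyloxy)-3-[2,4-bis(allyloxy)-3-prenylphenyl]-8-prenylchromane
Product: 31 (3S)-3-(2,4-dihydroxy-3-prenylphenyl)-8-prenylchroman-7-ol (target)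
Conditions: Pd(PPh3)4 (5 mol %), morpholine (10 equiv), THF, rt, argon
Reagents that add atoms: none
Why: Tsuji–Trost deallylation by zerovalent palladium passes the three O-allyl groups to morpholine under neutral conditions that leave the C-prenyl groups and the stereocentre unchanged.

**Compound list**

1 | resorcinol | Oc1cccc(O)c1 | starting material
2 | 1,3-bis(methoxymethoxy)benzene | COCOc1cccc(OCOC)c1 | intermediate
3 | [2,6-bis(methoxymethoxy)phenyl]lithium | [Li]c1c(OCOC)cccc1OCOC | intermediate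
4 | 1,3-bis(methoxymethoxy)-2-prenylbenzene | COCOc1cccc(OCOC)c1CC=C(C)C | intermediate
5 | [2,4-bis(methoxymethoxy)-3-prenylphenyl]lithium | [Li]c1ccc(OCOC)c(CC=C(C)C)c1OCOC | intermediate
6 | lithium (dimethylamino)[2,4-bis(methoxymethoxy)-3-prenylphenyl]methanolate | [Li+].[O-]C(N(C)C)c1ccc(OCOC)c(CC=C(C)C)c1OCOC | intermediate
7 | 2,4-bis(methoxymethoxy)-3-prenylbenzaldehyde | O=Cc1ccc(OCOC)c(CC=C(C)C)c1OCOC | intermediate
8 | 2,4-dihydroxy-3-prenylbenzaldehyde | O=Cc1ccc(O)c(CC=C(C)C)c1O | intermediate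
9 | 2,4-bis(allyloxy)-3-prenylbenzaldehyde | O=Cc1ccc(OCC=C)c(CC=C(C)C)c1OCC=C | intermediate
10 | 5-[2,4-bis(allyloxy)-3-prenylphenyl]-4-tosyl-4,5-dihydro-1,3-oxazole (racemic) | Cc1ccc(cc1)S(=O)(=O)C2N=COC2c3ccc(OCC=C)c(CC=C(C)C)c3OCC=C | intermediate
11 | N-{2-[2,4-bis(allyloxy)-3-prenylphenyl]-1-tosylethenyl}formamide (present as its potassium salt) | O=CNC(=Cc1ccc(OCC=C)c(CC=C(C)C)c1OCC=C)S(=O)(=O)c2ccc(C)cc2 | intermediate
12 | 2-[2,4-bis(allyloxy)-3-prenylphenyl]acetonitrile | N#CCc1ccc(OCC=C)c(CC=C(C)C)c1OCC=C | intermediate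
13 | 2-[2,4-bis(allyloxy)-3-prenylphenyl]acetamide | NC(=O)Cc1ccc(OCC=C)c(CC=C(C)C)c1OCC=C | intermediate
14 | potassium 2-[2,4-bis(allyloxy)-3-prenylphenyl]acetate | [K+].[O-]C(=O)Cc1ccc(OCC=C)c(CC=C(C)C)c1OCC=C | intermediate
15 | 2-[2,4-bis(allyloxy)-3-prenylphenyl]acetic acid | OC(=O)Cc1ccc(OCC=C)c(CC=C(C)C)c1OCC=C | intermediate
16 | (4R)-4-benzyl-1,3-oxazolidin-2-one | O=C1N[C@H](Cc2ccccc2)CO1 | starting material
17 | 2-[2,4-bis(allyloxy)-3-prenylphenyl]acetic pivalic anhydride | CC(C)(C)C(=O)OC(=O)Cc1ccc(OCC=C)c(CC=C(C)C)c1OCC=C | intermediate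
18 | (4R)-4-benzyl-3-{2-[2,4-bis(allyloxy)-3-prenylphenyl]acetyl}-1,3-oxazolidin-2-one | O=C(Cc1ccc(OCC=C)c(CC=C(C)C)c1OCC=C)N2[C@H](Cc3ccccc3)COC2=O | intermediate
19 | 4-(allyloxy)-2-hydroxy-3-prenylbenzaldehyde | O=Cc1ccc(OCC=C)c(CC=C(C)C)c1O | intermediate
20 | 4-(allyloxy)-2-(TBS-oxy)-3-prenylbenzaldehyde | O=Cc1ccc(OCC=C)c(CC=C(C)C)c1O[Si](C)(C)C(C)(C)C | intermediate
21 | (Z)-dibutylboron enolate of 18 | CCCCB(CCCC)O/C(=C\c1ccc(OCC=C)c(CC=C(C)C)c1OCC=C)N2[C@H](Cc3ccccc3)COC2=O | intermediate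
22 | O-dibutylboryl aldolate of 23 (2R,3R) | C=CCOc1ccc([C@H]([C@@H](OB(CCCC)CCCC)c2ccc(OCC=C)c(CC=C(C)C)c2O[Si](C)(C)C(C)(C)C)C(=O)N3[C@H](Cc4ccccc4)COC3=O)c(OCC=C)c1CC=C(C)C | intermediate
23 | (4R)-4-benzyl-3-[(2R,3R)-2-ArB-3-ArA-3-hydroxypropanoyl]-1,3-oxazolidin-2-one | C=CCOc1ccc([C@H]([C@@H](O)c2ccc(OCC=C)c(CC=C(C)C)c2O[Si](C)(C)C(C)(C)C)C(=O)N3[C@H](Cc4ccccc4)COC3=O)c(OCC=C)c1CC=C(C)C | intermediate
24 | benzylic cation from 23 (positive carbon bears ArA; adjacent stereocentre as in 25) | C=CCOc1ccc([C@H]([CH+]c2ccc(OCC=C)c(CC=C(C)C)c2O[Si](C)(C)C(C)(C)C)C(=O)N3[C@H](Cc4ccccc4)COC3=O)c(OCC=C)c1CC=C(C)C | intermediate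
25 | (4R)-4-benzyl-3-[(2S)-2-ArB-3-ArA-propanoyl]-1,3-oxazolidin-2-one | C=CCOc1ccc([C@H](Cc2ccc(OCC=C)c(CC=C(C)C)c2O[Si](C)(C)C(C)(C)C)C(=O)N3[C@H](Cc4ccccc4)COC3=O)c(OCC=C)c1CC=C(C)C | intermediate
26 | (2S)-2-ArB-3-ArA-propanal | C=CCOc1ccc([C@H](Cc2ccc(OCC=C)c(CC=C(C)C)c2O[Si](C)(C)C(C)(C)C)C=O)c(OCC=C)c1CC=C(C)C | intermediate
27 | (2S)-2-ArB-3-ArA-propan-1-ol | C=CCOc1ccc([C@H](Cc2ccc(OCC=C)c(CC=C(C)C)c2O[Si](C)(C)C(C)(C)C)CO)c(OCC=C)c1CC=C(C)C | intermediate
28 | (2S)-3-[4-(allyloxy)-2-hydroxy-3-prenylphenyl]-2-[2,4-bis(allyloxy)-3-prenylphenyl]propan-1-ol | C=CCOc1ccc([C@H](Cc2ccc(OCC=C)c(CC=C(C)C)c2O)CO)c(OCC=C)c1CC=C(C)C | intermediate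
29 | O-(triphenylphosphonio) derivative of 28 at the primary oxygen, as phenoxide zwitterion | C=CCOc1ccc([C@H](Cc2ccc(OCC=C)c(CC=C(C)C)c2[O-])CO[P+](c3ccccc3)(c4ccccc4)c5ccccc5)c(OCC=C)c1CC=C(C)C | intermediate
30 | (3S)-7-(allyloxy)-3-[2,4-bis(allyloxy)-3-prenylphenyl]-8-prenylchromane | C=CCOc1ccc([C@H]2COc3c(ccc(OCC=C)c3CC=C(C)C)C2)c(OCC=C)c1CC=C(C)C | intermediate
31 | (3S)-3-[2,4-dihydroxy-3-(3-methylbut-2-en-1-yl)phenyl]-8-(3-methylbut-2-en-1-yl)chroman-7-ol | CC(C)=CCc1c(O)ccc([C@H]2COc3c(ccc(O)c3CC=C(C)C)C2)c1O | target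

**Totals**
Total step count: 16. Longest linear sequence: 14 steps (1, 2, 3, 4, 5, 6, 7, 8, 11, 12, 13, 14, 15, 16).

**Three steps most likely to fail, with fallbacks**

Step 11 is the main risk. A stabilised arylacetyl boron enolate must add to a hindered, electron-rich aldehyde, so slow addition, retro-aldol and eroded facial selectivity are all possible. The fallback replaces the aldol/deoxygenation pair with an auxiliary-controlled enolate alkylation; it sets out from 15 and 20 and comes back to the route at 27. Aldehyde 20 is reduced (NaBH4, MeOH, 0 °C) to [4-(allyloxy)-2-(TBS-oxy)-3-prenylphenyl]methanol F1. This is converted (CBr4, PPh3, CH2Cl2, 0 °C) into 4-(allyloxy)-2-(TBS-oxy)-3-prenylbenzyl bromide F2, which is used at once. Acid 15 is coupled as in step 8 (through 17) with (4S)-4-benzyl-1,3-oxazolidin-2-one to give (4S)-4-benzyl-3-{2-[2,4-bis(allyloxy)-3-prenylphenyl]acetyl}-1,3-oxazolidin-2-one F3. The enantiomeric auxiliary is needed because the halide attacks the chelated enolate on the face opposite to the one the aldehyde uses in the boron aldol. The sodium (Z)-enolate F4 (NaHMDS, THF, −78 °C) is alkylated by F2 to give (4S)-4-benzyl-3-[(2S)-2-ArB-3-ArA-propanoyl]-1,3-oxazolidin-2-one F5. LiBH4 as in step 13 (through 26) then delivers 27.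

Step 12 is the second risk. The cation may lose a proton to give the 2,3-diarylacryloyl imide, may be captured by the ring B 2-allyloxy oxygen, or the acid may attack the prenyl groups. The fallback separates ionisation from reduction; it sets out from 23 and comes back at 25. Treatment of 23 with PhSH (3 equiv) and ZnI2 (0.5 equiv) in CH2Cl2 at 0 °C traps the cation with a much better nucleophile than silane and gives (4R)-4-benzyl-3-[(2S)-2-ArB-3-ArA-3-(phenylsulfanyl)propanoyl]-1,3-oxazolidin-2-one F6 as a mixture of epimers at the sulfur-bearing carbon. Bu3SnH and AIBN in toluene at 90 °C then cleave the benzylic C–S bond through the benzylic radical F7, which takes hydrogen from the stannane to give 25.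

Step 6 is the third risk. The Van Leusen reaction can stall at the oxazoline stage with an ortho-substituted, electron-rich aldehyde. The fallback is a Wittig homologation and oxidation; it sets out from 9 and comes back at 15, bypassing 12. Aldehyde 9 reacts with the ylide from (methoxymethyl)triphenylphosphonium chloride and KHMDS (THF, 0 °C) to give 1,3-bis(allyloxy)-4-(2-methoxyethenyl)-2-prenylbenzene F8 as an E/Z mixture. Mild hydrolysis (2 M HCl, THF, rt) gives 2-[2,4-bis(allyloxy)-3-prenylphenyl]acetaldehyde F9. Pinnick oxidation (NaClO2, NaH2PO4, large excess of 2-methylbut-2-ene, t-BuOH/H2O, 0 °C) then gives acid 15.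

**Further compounds**

F1 | step 11 | [4-(allyloxy)-2-(TBS-oxy)-3-prenylphenyl]methanol | OCc1ccc(OCC=C)c(CC=C(C)C)c1O[Si](C)(C)C(C)(C)C
F2 | step 11 | 4-(allyloxy)-2-(TBS-oxy)-3-prenylbenzyl bromide | BrCc1ccc(OCC=C)c(CC=C(C)C)c1O[Si](C)(C)C(C)(C)C
F3 | step 11 | (4S)-4-benzyl-3-{2-[2,4-bis(allyloxy)-3-prenylphenyl]acetyl}-1,3-oxazolidin-2-one | O=C(Cc1ccc(OCC=C)c(CC=C(C)C)c1OCC=C)N2[C@@H](Cc3ccccc3)COC2=O
F4 | step 11 | sodium (Z)-enolate of F3 | [Na+].[O-]/C(=C\c1ccc(OCC=C)c(CC=C(C)C)c1OCC=C)N2[C@@H](Cc3ccccc3)COC2=O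
F5 | step 11 | (4S)-4-benzyl-3-[(2S)-2-ArB-3-ArA-propanoyl]-1,3-oxazolidin-2-one | C=CCOc1ccc([C@H](Cc2ccc(OCC=C)c(CC=C(C)C)c2O[Si](C)(C)C(C)(C)C)C(=O)N3[C@@H](Cc4ccccc4)COC3=O)c(OCC=C)c1CC=C(C)C
F6 | step 12 | (4R)-4-benzyl-3-[(2S)-2-ArB-3-ArA-3-(phenylsulfanyl)propanoyl]-1,3-oxazolidin-2-one (both epimers at the sulfur-bearing carbon) | C=CCOc1ccc([C@H](C(Sc5ccccc5)c2ccc(OCC=C)c(CC=C(C)C)c2O[Si](C)(C)C(C)(C)C)C(=O)N3[C@H](Cc4ccccc4)COC3=O)c(OCC=C)c1CC=C(C)C
F7 | step 12 | benzylic radical from F6 (radical carbon bears ArA) | C=CCOc1ccc([C@H]([CH]c2ccc(OCC=C)c(CC=C(C)C)c2O[Si](C)(C)C(C)(C)C)C(=O)N3[C@H](Cc4ccccc4)COC3=O)c(OCC=C)c1CC=C(C)C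
F8 | step 6 | 1,3-bis(allyloxy)-4-(2-methoxyethenyl)-2-prenylbenzene (E/Z mixture) | COC=Cc1ccc(OCC=C)c(CC=C(C)C)c1OCC=C
F9 | step 6 | 2-[2,4-bis(allyloxy)-3-prenylphenyl]acetaldehyde | O=CCc1ccc(OCC=C)c(CC=C(C)C)c1OCC=C
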